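## The problem

Compound 13, 6-[(2R)-2-acetoxytridecyl]-2-hydroxy-4-methoxybenzoic acid, is a tetrasubstituted benzene with three neighbouring ring carbons occupied (benzoic acid numbering): C6 carries the CH2–CH(OAc)–C11H23 chain, C1 the carboxyl group and C2 a free hydroxyl, while C4 carries a methoxyl. A synthesis must therefore make an aryl–CH2 bond and an aryl–carboxyl bond on adjacent carbons and must tell the two phenolic oxygens apart. The only stereocenter is C2' of the side chain, (R)-configured. Nothing else in the molecule can steer it, so it has to come from the chiral pool or a chiral reagent, and afterwards it must never be a reacting atom. The functional groups tolerate little: the acetate does not survive hydroxide or alkoxide, and whenever the C2' oxygen is free while the carboxyl is free or activated, a six-membered lactone closes. The acetate must therefore come late and the last step must be neutral. The same lactonisation is the opportunity: the C6–CH2–CH(O) unit and the C1 carboxyl carbon, joined through the carbinol oxygen, form the hetero ring (ring B) of a 3-undecyl-3,4-dihydroisocoumarin. This is an arene with an alkyl group at the ortho carbon and an acyl group at the ipso carbon, the pattern a palladium–norbornene relay writes onto an aryl iodide. The C2 oxygen, once capped, fills the second ortho position of C1, so only the C6–H bond is left to react.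

## Retrosynthesis

**13 ⇒ 12.** The two O–CH2Ph bonds of benzyl 6-[(2R)-2-acetoxytridecyl]-2-(benzyloxy)-4-methoxybenzoate 12 are cut. Benzyl on both the phenol and the acid allows one neutral hydrogenolysis as the final step. A hydrolytic unmasking would strip the acetate and a Lewis-acid dealkylation would endanger the methyl ether. Compound 12 has the same skeleton but no acidic proton. The forward step only has to spare an acetate that is homobenzylic, not benzylic.

**12 ⇒ 11 ⇒ 9.** Cutting the acetyl–oxygen bond gives hydroxy ester 11. Joining its hydroxyl to the ester carbonyl, in place of the benzyl ester, gives lactone 9, (3R)-8-(benzyloxy)-6-methoxy-3-undecylisochroman-1-one. An open-chain hydroxy acid carried through the route would need two more protecting groups. In the lactone, carboxyl and carbinol protect each other, and 9 is exactly what the key step delivers. The forward direction asks that hydroxide open the ring to the potassium salt 10, that the carboxylate be alkylated at oxygen (which never activates the carbonyl carbon), and that 11 be acetylated before it can close back.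

**9 ⇒ 2 + 7 + 8.** Three bonds are cut: aryl–CH2 (C6–CH2), aryl–carbonyl (C1–C=O) and acyl–oxygen. The neighbouring cuts are weaker for this target. Lateral metalation of an ortho-toluate and addition to dodecanal would create the stereocenter without control. Ortho-lithiation of a benzamide followed by epoxide opening needs a stoichiometric alkyllithium beside a benzyl ether and a separate lactonisation. Building the arene from acyclic pieces is longer. The chosen cut reduces a 32-heavy-atom lactone to 2-(benzyloxy)-1-iodo-4-methoxybenzene 2, (R)-2-undecyloxirane 7 and carbon monoxide 8, joined in one operation. The forward reaction must alkylate one ortho position only, open the epoxide at CH2 only, and take up CO after the alkylation but before any direct C–O closure.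

**7 ⇒ 6 ⇒ 4 + 5 (from 3).** The C3–C4 bond of the tridecane chain is cut. (R)-Epichlorohydrin 4 supplies the stereocenter and three carbons, and decylmagnesium bromide 5, made from 1-bromodecane 3, supplies the rest. This is preferred to asymmetric epoxidation of a terminal alkene (poorly selective) and to a kinetic resolution (half the material lost). The forward reaction needs copper-catalysed attack at the epoxide CH2 and not at the CH2Cl carbon, then base closure of chlorohydrin 6.

**2 ⇒ 1.** The O–benzyl bond is cut. 2-Iodo-5-methoxyphenol 1 already has the iodine ortho to the hydroxyl and para to the methoxyl. The phenol is capped because a free phenoxide would compete for the epoxide and for palladium.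

## Roads not taken

**Alternative 1:** The cut runs through the benzene ring: ring bond C1–C6 and the ester C–O bond are opened, unfolding the arene into a 3,5,7-trioxo ester masked as a dioxinone.
- **Forward step.** The diketo-dioxinone A1 would be heated with benzyl alcohol A2. Cycloreversion of the dioxinone unmasks an acylketene, which A2 traps as the trioxo ester A3. A mild carbonate base then brings about the intramolecular aldol condensation and dehydration to the resorcylate A4.
- **Merits.** The reaction class is well established for 6-alkyl resorcylates. The substitution pattern is fixed by the chain, the benzyl ester is installed directly, and the stereocenter travels as a silyl ether.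
- **Weak points.** A1 needs its own multistep assembly from an enantiopure 3-silyloxy acid derivative. The β-silyloxy ketone in A1 and A3 can lose silanolate by E1cB elimination under the basic aromatisation. A4 has two free phenols, so a selective methylation at the C4 oxygen is needed. Desilylation then gives a hydroxy ester with the same lactonisation hazard as compound 11, followed by acetylation and hydrogenolysis.
- **Comparison.** Alternative 1 is better in one respect: each of its steps has close precedent, whereas the chosen plan rests on a domino process without direct precedent. Against that the chosen plan sets roughly half the step count, an arene whose oxygens are already differentiated when bought, and a fallback to lactone 9 by known chemistry.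

**Alternative 2:** Ring bonds C1–C2 and C5–C6 are cut, giving the oxygenated diene A5 and the chiral alkynoate A6.
- **Forward step.** A Diels–Alder reaction joins the CH2 terminus of A5 to the β-carbon of A6 and the ketene acetal carbon to the α-carbon. Loss of one methoxy group and acidic desilylation aromatise the adduct to A7.
- **Merits.** A7 is the benzyl ester of the target, with methoxyl and hydroxyl already differentiated and the acetate in place, so a single hydrogenolysis would finish the synthesis. No lactone and no hydroxy ester is passed. On paper this is the shortest endgame, and in that respect it is better than the chosen plan.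
- **Weak points.** A6 is a weak dienophile, activated by only one ester and carrying an alkyl group at the β-carbon. The diene A5 is thermally and hydrolytically fragile, and the forcing conditions needed favour open-chain conjugate addition over ring closure. The propargylic CH2 of A6 lies between the alkyne and the acetoxy-bearing carbon, so isomerisation to the allene and loss of the acetate threaten. A6 itself needs several steps from epoxide 7.
- **Comparison.** The chosen plan buys its arene instead of making it with a mismatched cycloaddition partner, and its key step is built from elementary steps that are each separately established.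

**Alternative 3:** Ring bonds C5–C6 and C3–C4 are cut, giving the 2-pyrone-5-carboxylate A8 and 1,1-dimethoxyethene A9.
- **Forward step.** An inverse-demand [4+2] addition joins the CH2 carbon of A9 to pyrone C6. The bridged lactone adduct decarboxylates and eliminates one methoxy group to give A10, which is the very compound numbered 12 in the chosen route.
- **Merits.** Regiochemistry follows from polarity. The sequence never passes through hydroxy ester 11, and this cycloaddition type is known for alkoxy benzoates. In these respects it is as good as or better than the chosen plan.
- **Weak points.** A8 is a fully substituted heterocycle, more complex than anything in the chosen route. Its preparation needs a chiral β-keto ester, a pyrone ring closure and a regioselective O-benzylation of a 4-hydroxy-2-pyrone. The bond-forming carbon C6 of A8 is substituted and its C4 benzyloxy group donates electrons, both of which slow the cycloaddition. The acetate lies β to an acidic pyrone–CH2 and can be eliminated.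
- **Comparison.** Both roads meet at 12. The chosen plan reaches 12 in six steps from three simple commercial materials, whereas Alternative 3 must first build A8 in at least as many steps before its key step.

Key step: step 4

Remark: ring positions are numbered as in the benzoic acid (C1 bears the carboxyl group). Carbon monoxide supplies the carboxyl carbon and is therefore numbered as a starting material. Catalyst-bound palladium intermediates of step 4 are not numbered.

## Route

Step 1
Reactants: 1 2-iodo-5-methoxyphenol
Product: 2 2-(benzyloxy)-1-iodo-4-methoxybenzene
Conditions: BnBr (1.1 equiv), K2CO3, DMF, rt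
Reagents that add atoms: benzyl bromide, BrCc1ccccc1
Why: Williamson ether synthesis on an unhindered phenoxide; the benzyl ether masks the phenol during the palladium chemistry and becomes the ortho blocking group that the key step needs.

Step 2
Reactants: 3 1-bromodecane; 4 (R)-epichlorohydrin
Product: 6 (R)-1-chlorotridecan-2-ol, via decylmagnesium bromide 5 (not isolated)
Conditions: Mg turnings, THF, 40 °C; then CuI (10 mol %), 4, THF, −40 to −20 °C; aq. NH4Cl
Reagents that add atoms: none
Why: Grignard formation followed by copper-catalysed SN2 opening of the epoxide at its unsubstituted CH2 carbon, which at low temperature is faster than displacement of chloride; the stereocenter of 4 keeps its C–O bond and is not a reacting atom, so 6 is (R) (the CH2Cl group still outranks the alkyl-bearing CH2, so the descriptor is unchanged).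

Step 3
Reactants: 6 (R)-1-chlorotridecan-2-ol
Product: 7 (R)-2-undecyloxirane [(R)-1,2-epoxytridecane]
Conditions: powdered NaOH, Et2O, rt
Reagents that add atoms: none
Why: Intramolecular Williamson reaction (3-exo-tet); the alkoxide displaces chloride at the primary carbon, so the configuration of the carbinol carbon is retained.

Step 4
Reactants: 2 2-(benzyloxy)-1-iodo-4-methoxybenzene; 7 (R)-2-undecyloxirane; 8 carbon monoxide
Product: 9 (3R)-8-(benzyloxy)-6-methoxy-3-undecylisochroman-1-one
Conditions: 7 (1.5 equiv), Pd(OAc)2 (10 mol %), XPhos (20 mol %), potassium 5-norbornene-2-carboxylate (50 mol %), K2CO3 (2 equiv), CO/N2 1:9 (1 atm, balloon), NMP, 70 °C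
Reagents that add atoms: none
Why: Proposed new method: zerovalent palladium adds to the C–I bond of 2, the norbornene carboxylate inserts, and the only free ortho C–H (C6 of the future benzoate, the other ortho carbon carrying the benzyloxy group) is palladated to give the aryl norbornyl palladacycle; this divalent palladacycle opens epoxide 7 at its unsubstituted CH2 carbon in an SN2-type oxidative addition to a tetravalent palladium alkoxide, and reductive elimination forms the aryl–CH2 bond. The now doubly ortho-substituted aryl norbornyl palladium species expels the norbornene by β-carbon elimination, and the hindered aryl divalent palladium species, chelated by the pendant alkoxide, inserts CO into the aryl–Pd bond. The lactone ring, the only ring formed, then closes by attack of the alkoxide on the acyl palladium carbon, a 6-exo-trig acyl substitution equivalent to C–O reductive elimination from a seven-membered acyl alkoxo palladacycle, which returns zerovalent palladium. The closest known reaction types are the Catellani ortho-alkylation of aryl iodides with epoxides, which ends in ipso C–O closure to 2,3-dihydrobenzofurans or in ipso Heck coupling, and the carbonylative lactonisation of aryl halides carrying a hydroxyalkyl side chain; the proposal places CO insertion between the two. No stereocenter is created: the carbinol carbon of 7 keeps its C–O bond and all its substituents, so the (R) configuration passes into 9 unchanged. The step needs alkylation at one ortho position only, secured by the benzyloxy group at the other, and attack at the epoxide CH2, secured by the steric bias of the SN2-type opening. It also needs carbonylation only after norbornene extrusion: CO is kept dilute while the strained alkene is present in high concentration, so norbornene insertion should outrun CO insertion at the first aryl palladium stage, whereas at the second stage CO insertion competes only with the slow C(sp2)–O reductive elimination.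

Step 5
Reactants: 9 (3R)-8-(benzyloxy)-6-methoxy-3-undecylisochroman-1-one
Product: 11 benzyl 2-(benzyloxy)-6-[(2R)-2-hydroxytridecyl]-4-methoxybenzoate, via potassium hydroxy carboxylate 10 (not isolated)
Conditions: KOH (1.1 equiv), EtOH/H2O, 70 °C; evaporate, toluene azeotrope; then BnBr (1.3 equiv), DMF, 0 °C to rt; pH 7 buffer work-up, crude used at once
Reagents that add atoms: potassium hydroxide, [K+].[OH-]; benzyl bromide, BrCc1ccccc1
Why: Saponification of the lactone (acyl–oxygen cleavage, stereocenter untouched) followed by SN2 O-alkylation of the carboxylate; alkylation at the carboxylate oxygen makes the ester without ever activating the carbonyl carbon towards the neighbouring hydroxyl, and the resulting 2,6-disubstituted benzoate should be slow to re-lactonise under neutral conditions.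

Step 6
Reactants: 11 benzyl 2-(benzyloxy)-6-[(2R)-2-hydroxytridecyl]-4-methoxybenzoate
Product: 12 benzyl 6-[(2R)-2-acetoxytridecyl]-2-(benzyloxy)-4-methoxybenzoate
Conditions: Ac2O, pyridine, DMAP (5 mol %), CH2Cl2, 0 °C
Reagents that add atoms: acetic anhydride, CC(=O)OC(C)=O
Why: DMAP-catalysed acylation of a secondary alcohol, fast at 0 °C and run without any base strong enough to form the alkoxide, so acetyl transfer should outpace ring closure onto the hindered benzyl ester; only the O–H bond reacts, so the configuration is retained.

Step 7
Reactants: 12 benzyl 6-[(2R)-2-acetoxytridecyl]-2-(benzyloxy)-4-methoxybenzoate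
Product: 13 6-[(2R)-2-acetoxytridecyl]-2-hydroxy-4-methoxybenzoic acid
Conditions: H2 (1 atm), 10% Pd/C, EtOAc, rt
Reagents that add atoms: none
Why: Catalytic hydrogenolysis cleaves the benzyl ester and the aryl benzyl ether under neutral conditions; the acetate sits on a homobenzylic carbon and the methyl ether is inert, so the free acid, the free phenol and the intact acetate should be revealed together.

## Compound list

1 | 2-iodo-5-methoxyphenol | COc1ccc(I)c(O)c1 | starting material
2 | 2-(benzyloxy)-1-iodo-4-methoxybenzene | COc1ccc(I)c(OCc2ccccc2)c1 | intermediate
3 | 1-bromodecane | CCCCCCCCCCBr | starting material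
4 | (R)-epichlorohydrin [(R)-2-(chloromethyl)oxirane] | ClC[C@H]1CO1 | starting material
5 | decylmagnesium bromide | CCCCCCCCCC[Mg]Br | intermediate
6 | (R)-1-chlorotridecan-2-ol | CCCCCCCCCCC[C@@H](O)CCl | intermediate
7 | (R)-2-undecyloxirane [(R)-1,2-epoxytridecane] | CCCCCCCCCCC[C@@H]1CO1 | intermediate
8 | carbon monoxide | [C-]#[O+] | starting material
9 | (3R)-8-(benzyloxy)-6-methoxy-3-undecylisochroman-1-one | CCCCCCCCCCC[C@@H]1Cc2cc(OC)cc(OCc3ccccc3)c2C(=O)O1 | intermediate
10 | potassium 2-(benzyloxy)-6-[(2R)-2-hydroxytridecyl]-4-methoxybenzoate | CCCCCCCCCCC[C@H](Cc1cc(OC)cc(OCc2ccccc2)c1C(=O)[O-])O.[K+] | intermediate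
11 | benzyl 2-(benzyloxy)-6-[(2R)-2-hydroxytridecyl]-4-methoxybenzoate | CCCCCCCCCCC[C@H](Cc1cc(OC)cc(OCc2ccccc2)c1C(=O)OCc1ccccc1)O | intermediate
12 | benzyl 6-[(2R)-2-acetoxytridecyl]-2-(benzyloxy)-4-methoxybenzoate | CCCCCCCCCCC[C@H](Cc1cc(OC)cc(OCc2ccccc2)c1C(=O)OCc1ccccc1)OC(C)=O | intermediate
13 | 6-[(2R)-2-acetoxytridecyl]-2-hydroxy-4-methoxybenzoic acid | CCCCCCCCCCC[C@H](Cc1cc(OC)cc(O)c1C(=O)O)OC(C)=O | target

## Step count and risks

Total: 7 steps. Longest linear sequence: 6 steps (steps 2, 3, 4, 5, 6, 7, from 1-bromodecane 3 and (R)-epichlorohydrin 4).

**Step 4 (key step, beyond precedent).**
- **What may go wrong.** CO may capture the first aryl palladium species before the norbornene has inserted, giving plain carbonylation of the C–I bond without ortho alkylation. CO may insert into the palladacycle in competition with the comparatively slow epoxide opening. If the gas is too dilute, ipso C–O closure to the five-membered cyclic ether may occur without CO uptake. The catalyst may also aggregate under CO. The window between too much and too little CO may be narrow.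
- **Fallback by known chemistry.** Compound 2 is converted with carbon monoxide 8 and water by palladium-catalysed hydroxycarbonylation (Pd(OAc)2, PPh3, K2CO3, DMF/H2O, 80 °C, then acidification) into 2-(benzyloxy)-4-methoxybenzoic acid F1. F1 then undergoes carboxylate-directed ortho C–H alkylation with epoxide 7 (Pd(OAc)2, KOAc, hexafluoroisopropanol, mild heating). This is a known route from benzoic acids and terminal epoxides to 3-substituted 3,4-dihydroisocoumarins: the only free ortho C–H of F1 is palladated, the epoxide is opened at CH2 and the hydroxy acid lactonises, returning to the route at 9. The same bonds are formed in the reverse order, with the carbonyl first and the alkyl group second. Material lost to premature carbonylation in step 4 would appear as this same acid after aqueous work-up and can be fed into the fallback.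

**Step 5.**
- **What may go wrong.** The hydroxy ester may close back to the lactone, with loss of the benzyl ester, during alkylation or work-up, because any residual hydroxide turns the alcohol into an alkoxide beside the ester. That alkoxide may also be benzylated. The hazard lasts until the acetyl group is on in step 6. Lactone regenerated this way is not lost and can be recycled.
- **Fallback.** From salt 10 the alcohol is blocked before the ester is made. TBSCl and imidazole in DMF give tert-butyldimethylsilyl 2-(benzyloxy)-6-[(2R)-2-(tert-butyldimethylsilyloxy)tridecyl]-4-methoxybenzoate F2. K2CO3 in aqueous MeOH cleaves only the silyl ester to 2-(benzyloxy)-6-[(2R)-2-(tert-butyldimethylsilyloxy)tridecyl]-4-methoxybenzoic acid F3, which cannot lactonise. BnBr and KHCO3 in DMF give benzyl 2-(benzyloxy)-6-[(2R)-2-(tert-butyldimethylsilyloxy)tridecyl]-4-methoxybenzoate F4. HF·pyridine in THF then releases the alcohol under non-basic conditions, returning to the route at 11, which is acetylated at once as in step 6.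

**Step 2.**
- **What may go wrong.** The Grignard reagent may partly attack the chloromethyl carbon instead of the epoxide CH2, which after step 3 would lower the enantiomeric purity. Magnesium halide may open the epoxide to halohydrins. Homocoupling during Grignard formation may lower the titre.
- **Fallback.** The stereocenter is set by catalyst-controlled resolution instead of the chiral pool. Decylmagnesium bromide 5 is coupled with allyl bromide to tridec-1-ene F5. mCPBA in CH2Cl2 gives racemic 2-undecyloxirane F6. Hydrolytic kinetic resolution with 0.55 equivalents of water and the enantiomer of the chiral (salen)Co(OAc) complex that hydrolyses the (S)-epoxide leaves the (R)-epoxide, returning to the route at 7 after distillation from the diol.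

## Further compounds

F1 | step 4 | 2-(benzyloxy)-4-methoxybenzoic acid | COc1ccc(C(=O)O)c(OCc2ccccc2)c1
F2 | step 5 | tert-butyldimethylsilyl 2-(benzyloxy)-6-[(2R)-2-(tert-butyldimethylsilyloxy)tridecyl]-4-methoxybenzoate | CCCCCCCCCCC[C@H](Cc1cc(OC)cc(OCc2ccccc2)c1C(=O)O[Si](C)(C)C(C)(C)C)O[Si](C)(C)C(C)(C)C
F3 | step 5 | 2-(benzyloxy)-6-[(2R)-2-(tert-butyldimethylsilyloxy)tridecyl]-4-methoxybenzoic acid | CCCCCCCCCCC[C@H](Cc1cc(OC)cc(OCc2ccccc2)c1C(=O)O)O[Si](C)(C)C(C)(C)C
F4 | step 5 | benzyl 2-(benzyloxy)-6-[(2R)-2-(tert-butyldimethylsilyloxy)tridecyl]-4-methoxybenzoate | CCCCCCCCCCC[C@H](Cc1cc(OC)cc(OCc2ccccc2)c1C(=O)OCc1ccccc1)O[Si](C)(C)C(C)(C)C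
F5 | step 2 | tridec-1-ene | CCCCCCCCCCCC=C
F6 | step 2 | racemic 2-undecyloxirane | CCCCCCCCCCCC1CO1
A1 | alternative 1 | (R)-6-[6-(tert-butyldimethylsilyloxy)-2,4-dioxoheptadecyl]-2,2-dimethyl-4H-1,3-dioxin-4-one | CCCCCCCCCCC[C@H](CC(=O)CC(=O)CC1=CC(=O)OC(C)(C)O1)O[Si](C)(C)C(C)(C)C
A2 | alternative 1 | benzyl alcohol | OCc1ccccc1
A3 | alternative 1 | benzyl (R)-9-(tert-butyldimethylsilyloxy)-3,5,7-trioxoicosanoate | CCCCCCCCCCC[C@H](CC(=O)CC(=O)CC(=O)CC(=O)OCc1ccccc1)O[Si](C)(C)C(C)(C)C
A4 | alternative 1 | benzyl (R)-6-[2-(tert-butyldimethylsilyloxy)tridecyl]-2,4-dihydroxybenzoate | CCCCCCCCCCC[C@H](Cc1cc(O)cc(O)c1C(=O)OCc1ccccc1)O[Si](C)(C)C(C)(C)C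
A5 | alternative 2 | 1,3-dimethoxy-1-(trimethylsilyloxy)buta-1,3-diene | C=C(OC)C=C(OC)O[Si](C)(C)C
A6 | alternative 2 | benzyl (R)-5-acetoxyhexadec-2-ynoate | CCCCCCCCCCC[C@H](CC#CC(=O)OCc1ccccc1)OC(C)=O
A7 | alternative 2 | benzyl (R)-6-(2-acetoxytridecyl)-2-hydroxy-4-methoxybenzoate | CCCCCCCCCCC[C@H](Cc1cc(OC)cc(O)c1C(=O)OCc1ccccc1)OC(C)=O
A8 | alternative 3 | benzyl 6-[(R)-2-acetoxytridecyl]-4-(benzyloxy)-2-oxo-2H-pyran-5-carboxylate | CCCCCCCCCCC[C@H](CC1=C(C(=O)OCc2ccccc2)C(OCc2ccccc2)=CC(=O)O1)OC(C)=O
A9 | alternative 3 | 1,1-dimethoxyethene | C=C(OC)OC
A10 | alternative 3 | benzyl (R)-6-(2-acetoxytridecyl)-2-(benzyloxy)-4-methoxybenzoate (identical with 12) | CCCCCCCCCCC[C@H](Cc1cc(OC)cc(OCc2ccccc2)c1C(=O)OCc1ccccc1)OC(C)=O
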